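- The ratio of target to side product A is what I need from the green flask, and from 12.0 min on neither reading moves beyond the scatter.

- green: starting material 0.20 M; partner 0.80 M; protic impurity 0.060 M; capture agent 4 mM; the very flask that is asked about, followed so far
- flask: starting material 0.20 M; partner 0.800 M; protic impurity 0.0600 M; capture agent 4.00 mM; time 6.0 h

green run (percent of the starting material charged)

| time / min | target / % | side product A / % |
|---|---|---|
| 3.00 | 7 | 22 |
| 5.00 | 13 | 30 |
| 8.00 | 17 | 33 |
| 12.0 | 19 | 41 |
| 20.0 | 18 | 40 |
| 30.0 | 19 | 41 |
| 40.0 | 19 | 41 |

(each reading ± 2 percentage points)



* ratio of target to side product A at 10 s
* ratio of target to side product A at 6.0 h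

- If side product A rises in first-order fashion to 41%, its 22% at 3.00 min gives a halving time of 2.70 min.
- The green flask's 6.0 h is 133 such times, and the readings are flat by 40.0 min, so I take the late ratio from the flat stretch.
- The last reading alone gives 0.463, and I commit to about that for 6.0 h.
- That single reading is the weak link, so I replace it. The last 4 readings give 0.460: this is the end ratio, target summed over those readings divided by side product A summed over the same readings.
- My reckoning gives no figure for 10 s, which lies 18.0 times earlier than the first reading, and that reading's own ratio, 0.318, carries the scatter.
- The forecast gives 0.22 at 10 s and 0.46 at 6.0 h, and calls the early figure “poorly constrained because it is an extrapolation”. Its late figure rests on the same readings as my end ratio, so their closeness is no check.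
- The simulation gives 1.30 at 10 s and 0.473 at 6.0 h, so the early ratio is 5.91 times the forecast.

    capture agent + open intermediate → trapped intermediate (k = 0.00150 /M/s)
    open intermediate → side product B (k = 0.00300 /s)
    starting material → target (k = 0.00130 /s)
    partner → decomposed reagent (k = 0.0230 /s)
    open intermediate → side product A (k = 0.00440 /s)
    starting material + protic impurity → quenched substrate (k = 0.0200 /M/s)
    starting material ⇌ open intermediate (K = 0.680, k = 0.0570 /s)

- In the green flask, target and side product A stand level at 14.5 s, later than 10 s and far earlier than the first reading, and the ratio ends at 0.473, beside my end ratio of 0.460. In the further flask charged with 0.80 M of starting material, 0.460 times its 43.2% of side product A gives 19.9% of target, and at 6.0 h that flask holds 20.4%.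

Readings and results come from a simulation with constants of no real substance; scatter was added.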